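## Structural features

The target is a chroman. Ring B (O1, C2, C3, C4) is fused through C4a–C8a to ring A, a pentasubstituted phloroglucinol with a free hydroxyl on C5, a methyl ether on C7, the ring oxygen O1 on C8a, one hydrogen on C6 and an (E)-4-hydroxycinnamoyl ketone on C8. Ring A and its C8 acyl group thus form the A-ring half of a chalcone. C2 carries a 4-hydroxyphenyl group and C4 a 2-hydroxy-4-(4-hydroxyphenyl)butyl chain (C1'–C4'), so the line C2–C3–C4–C1'–C2'–C3'–C4' with its two aryl ends is a diarylheptanoid, joined to the chalcone through O1–C2 and C4–C4a. The three stereocentres C2 (R), C4 (S) and C2' (R) are not contiguous: C2 and C4 are 1,3 across C3 (trans), and C4 and C2' are 1,3 across C1', so none can be set by 1,2-induction. The fragile points are the C2–O1 bond (a benzylic aryl ether activated by a para oxygen, which can ionise under acid), the enone (no hydrogenolysis or strong nucleophiles late), and the C2' hydroxyl, which could capture a C2 cation to give an isomeric oxane. The real difficulty is ring A, where three oxygens with three different fates and two different carbon substituents sit on one benzene, and C4, which lies between two nearly alike CH2–CH(O) arms. The key step exploits the O–C–O–C–O alternation of ring A with the C4 chain on C4a between C5 and C8a: C5–C6–C7–C8 with oxygen on C5 and C7 is a 3-methoxy vinylketene, and C4a–C8a with oxygen on C8a is a siloxyalkyne, so a ketene–alkyne benzannulation delivers C5–OH, C7–OMe and C8a–OSi already differentiated.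

## Logic of the disconnections

**Protecting groups and the C8–carbonyl bond.** 39 is 38 without its four acetal groups and its silyl ether. 38 is cut at C8–C(=O) into 33 and 36. The enone is the most reactive function, so it is brought in last as a complete acyl unit; no earlier step then meets a Michael acceptor. The chalcone half shrinks to a small amide. The forward step demands that bromine–lithium exchange at C8 outruns ortho-metalation and that the aryllithium adds 1,2 to 36; the deprotection must spare the C2–O1 bond.

**C8–Br.** 33 goes back to 32. Only C6 and C8 carry hydrogen, and the electrophile must choose C8. The bias is steric and conformational: C8 lies between the methyl ether and the ring oxygen, C6 between two free alkoxy groups.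

**O1–C2.** 32 goes back to 31, then 30, then 29. C2 is benzylic and para-oxygenated, so its hydroxyl ionises under mild acid and the C8a phenol closes ring B. The C2 configuration need not be carried; it is decided in the closure, where trans is favoured. This removes ring B and one stereocentre from the problem. Two demands follow, and both shape the precursor:
- The C8a oxygen must be the only free phenol. The C5 hydroxyl of 29 is therefore capped (30) before fluoride releases the C8a oxygen (31). With both flanking hydroxyls free, ring A would be constitutionally symmetric and the identity of C5 and C8a would be lost.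
- The C2 and C2' oxygens must differ. C2 carries a triethylsilyl group and C2' a tert-butyldimethylsilyl group, so only the benzylic carbinol is unmasked and the C2' oxygen stays silylated and poorly nucleophilic.

**Ring A (key).** 29 is cut at C4a–C5, C8–C8a and C5–C6 into 21 and 25. The pentasubstituted arene becomes a four-carbon diazo ketone and an ynol ether, and all stereochemistry resides in 21. The forward step demands one regiochemistry in the ketene–alkyne addition, no free O–H in 21, and survival of the propargylic centre C4.

**Ynol ether and alkyne.** 21 goes back to 18 (C8a–O bond, by oxidation of the acetylide), 17, 16 (C4a–C8a bond, by one-carbon homologation of the lactol) and 15. This avoids an open-chain γ-hydroxy ester, which would relactonise. The demands are no epimerisation at C4 during homologation and O-silylation, not C-silylation, of the ynolate.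

**C4–C1'.** 15 is cut into 4 and 13. Alkylation of a γ-substituted butyrolactone enolate is trans selective, so the C2 centre controls C4. Two fragments of similar size result, each with one stereocentre. The demand is SN2 displacement at a β-siloxy primary iodide on the enolate face anti to the aryl group.

**C2 stereocentre.** 4 goes back to 2 and 1 by asymmetric reduction of the aryl ketone and lactonisation. This centre is a relay: it controls C4 in 15 and is set anew in 32.

**Side chain.** 13 goes back to 12, 11, then 8 and 9 (C3'–C4' bond), 6 and 5. C2' comes from the chiral pool. The Grignard reagent must form without homocoupling and must open the epoxide at its CH2 carbon.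

**Diazo ketone.** 25 goes back to 23 and 22. The diazo group is installed by diazo transfer to a methyl ketone, because an enoyl chloride treated with a diazoalkane would also undergo dipolar cycloaddition at its C=C bond.

**Amide.** 36 goes back to 35 and 34 by protection and aminolysis.

## Other disconnections considered

**Alternative 1:** The cut is O1–C2 together with C3–C4, so ring B comes from an ortho-quinone methide of ring A and a styrene that supplies C2 and C3. A chiral phosphoric acid would protonate the alkene of the ortho-hydroxystyrene A2 at C1'. The resulting quinone methide (C8a=O, C4a=C4) would add 4-acetoxystyrene A3 across oxygen and C4 to give the protected 8-acetyl chroman A1.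
- In its favour: ring B, C2 and C4 arise in one convergent catalytic step; C2 and C3 come from a commodity alkene; the acetyl group already sits on C8, so the enone needs only an aldol condensation.
- Against it here: such cycloadditions usually favour the 2,4-cis chroman, whereas trans is required, so a C2 epimerisation through the benzylic cation would still be needed. The catalyst must set C4 beside the existing C2' centre (matched or mismatched). The phenol of A2 is hydrogen bonded to the acetyl group, and A3 is only moderately electron rich. The benzyl ethers of A1 must be removed before the enone is made.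
- Above all, A2 is a hexasubstituted benzene with its three oxygens already told apart. The regiochemical problem of ring A is moved into the making of A2, not solved.
- Comparison: on step economy after the arene is in hand, this alternative is the better one. At C2 both plans end with the same thermodynamic argument and are equal. At C4 the chosen plan uses a lactone alkylation with a well-understood facial bias, the alternative a catalyst working against the intrinsic preference. On ring A the chosen plan is stronger.

**Alternative 2:** The cut is O1–C8a together with the C8–carbonyl bond. Lithium 2,2,6,6-tetramethylpiperidide would deprotonate the carbinol of bromoarene A5 and then C8–H. Loss of bromide would give the C8–C8a aryne, the C2 alkoxide would add at C8a, and the C8 aryllithium would be acylated by the Weinreb amide A6 to give the fully silylated target A4.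
- In its favour: two bonds, ring B and the whole enone form in one flask, replacing four steps of the chosen plan; on end-game step economy it is clearly better. Addition at C8a is favoured by ring size and by the C7 methoxy group, which stabilises the anion at C8. C2 is carried with retention and no cation, so in fidelity at C2 it is at least the equal of the chosen closure. All-silyl protection allows a fluoride end game, gentler on the C2–O1 bond than the acid of the chosen plan; this is a real advantage.
- Against it here: the aryllithium is formed beside the conjugate acid of the base and may be protonated before it meets A6. The base may add to the aryne or attack A6. Both C2 and C4 need absolute control, with no thermodynamic correction. A5 carries bromine where the chosen plan has an oxygen, so a regiodefined arene must still be made.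
- Comparison: mechanistically the alternative stacks three consecutive events in one operation and is the riskier. Structurally it leaves ring A as the open question that the chosen plan answers.

**Alternative 3:** The cut is again O1–C2, made by C–H oxidation. DDQ would oxidise the free 4-alkylphenol of A8 to the para-quinone methide at C2, and the C8a hydroxyl would add to it in 1,6 fashion to give chroman A7.
- In its favour: C2 needs no oxygen in the precursor, so one stereocentre, one protecting group and the asymmetric reduction disappear. The C2 configuration is settled in the closure by the same conformational argument as in the chosen plan (equal on this point). The chain is simpler, which makes this alternative the better on step economy of the chain.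
- Against it here: without the C2 carbinol, the lactone relay that sets C4 is gone, so C4 needs its own asymmetric method. DDQ could also abstract hydride from C4–H (tertiary, benzylic to ring A) or oxidise A7 again at C2. The C8a phenol is deactivated by hydrogen bonding to the acetyl group. The pivalates must survive the base of the later aldol condensation.
- Comparison: same bond and same thermodynamic logic as the chosen closure. The chosen plan pays with a pre-installed leaving group, which it also uses to control C4, and gains chemoselectivity because only the carbinol carbon can ionise. The alternative is shorter but leaves oxidant selectivity and C4 open, and it too presupposes a differentiated ring A.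

Key step: step 15

Remark on the chemistry: chroman numbering (O1, C2, C3, C4, C4a, C5 to C8, C8a; side chain C1' to C4' counted from C4) is used for the open-chain intermediates as well, and the ketene carbonyl carbon of the key step is taken to become C5 throughout.

## Route

Step 1
Reactants: 1 4-(4-hydroxyphenyl)-4-oxobutanoic acid
Product: 2 methoxymethyl 4-[4-(methoxymethoxy)phenyl]-4-oxobutanoate
Conditions: MOMCl (2.4 equiv), i-Pr2NEt, CH2Cl2, 0 °C → rt
Reagents that add atoms: chloromethyl methyl ether (MOMCl), COCCl
Why: O-alkylation of the phenol and the carboxylate (Williamson-type acetal formation) masks the phenol for the later basic steps and turns the acid into an activated ester that should lactonise after reduction.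

Step 2
Reactants: 2 methoxymethyl 4-[4-(methoxymethoxy)phenyl]-4-oxobutanoate
Product: 4 (5R)-5-[4-(methoxymethoxy)phenyl]oxolan-2-one, via hydroxy ester 3 (not isolated)
Conditions: RuCl[(R,R)-TsDPEN](p-cymene) (1 mol %), HCO2H/Et3N (5:2), EtOAc, 40 °C
Reagents that add atoms: none
Why: Noyori asymmetric transfer hydrogenation of the aryl ketone; the (R,R)-diamine ligand should deliver hydride to the face that gives the (R)-benzylic alcohol (aryl versus alkyl differentiation), and the γ-hydroxy ester should close to the lactone with loss of methoxymethanol.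

Step 3
Reactants: 5 4-(hydroxymethyl)phenol
Product: 6 [4-(methoxymethoxy)phenyl]methanol
Conditions: MOMCl, K2CO3, acetone, 0 °C → rt
Reagents that add atoms: chloromethyl methyl ether (MOMCl), COCCl
Why: K2CO3 deprotonates only the phenol, which is far more acidic than the benzylic alcohol, so the Williamson alkylation should be selective for the phenolic oxygen.

Step 4
Reactants: 6 [4-(methoxymethoxy)phenyl]methanol
Product: 8 1-(chloromethyl)-4-(methoxymethoxy)benzene, via mesylate 7 (not isolated)
Conditions: MsCl, Et3N, CH2Cl2, 0 °C → rt
Reagents that add atoms: methanesulfonyl chloride (chlorine atom), CS(=O)(=O)Cl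
Why: Mesylation followed by chloride displacement in the same flask; the para-alkoxybenzylic mesylate is so reactive that the chloride of the ammonium salt should replace it at once, and the amine keeps the medium non-acidic for the acetal.

Step 5
Reactants: 8 1-(chloromethyl)-4-(methoxymethoxy)benzene; 9 (R)-epichlorohydrin
Product: 11 (2R)-1-chloro-4-[4-(methoxymethoxy)phenyl]butan-2-ol, via benzylic Grignard reagent 10 (not isolated)
Conditions: Mg, THF, 0 °C; then 9, CuBr·SMe2 (10 mol %), THF, −40 → −20 °C
Reagents that add atoms: none
Why: Copper-catalysed epoxide opening by a Grignard reagent at the unsubstituted carbon should be faster than chloride displacement; it forms the C3'–C4' bond and leaves the stereocentre of 9 untouched as C2' (R).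

Step 6
Reactants: 11 (2R)-1-chloro-4-[4-(methoxymethoxy)phenyl]butan-2-ol
Product: 12 tert-butyl{[(2R)-1-chloro-4-[4-(methoxymethoxy)phenyl]butan-2-yl]oxy}dimethylsilane
Conditions: TBSCl, imidazole, DMF, rt
Reagents that add atoms: tert-butyldimethylsilyl chloride (TBSCl), CC(C)(C)[Si](C)(C)Cl
Why: Standard silylation of a secondary alcohol; the robust silyl ether must last until the final step and keeps the C2' oxygen poorly nucleophilic.

Step 7
Reactants: 12 tert-butyl{[(2R)-1-chloro-4-[4-(methoxymethoxy)phenyl]butan-2-yl]oxy}dimethylsilane
Product: 13 tert-butyl{[(2R)-1-iodo-4-[4-(methoxymethoxy)phenyl]butan-2-yl]oxy}dimethylsilane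
Conditions: NaI, butan-2-one, 80 °C
Reagents that add atoms: sodium iodide, [Na+].[I-]
Why: Finkelstein halide exchange, driven by precipitation of NaCl, gives the more reactive iodide needed for the enolate alkylation.

Step 8
Reactants: 4 (5R)-5-[4-(methoxymethoxy)phenyl]oxolan-2-one; 13 tert-butyl{[(2R)-1-iodo-4-[4-(methoxymethoxy)phenyl]butan-2-yl]oxy}dimethylsilane
Product: 15 (3R,5R)-3-{(2R)-2-[(tert-butyldimethylsilyl)oxy]-4-[4-(methoxymethoxy)phenyl]butyl}-5-[4-(methoxymethoxy)phenyl]oxolan-2-one (3,5-trans), via lithium enolate 14 (not isolated)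
Conditions: LiN(i-Pr)2, THF, −78 °C; then 13, DMPU, −78 → −30 °C
Reagents that add atoms: none
Why: Alkylation of a γ-substituted butyrolactone enolate; the iodide should approach the planar enolate from the face opposite the C5 aryl group, which sets C4 trans to the aryl group (1,3-induction) in the absolute sense of the target, and DMPU raises the enolate reactivity toward the β-branched iodide.

Step 9
Reactants: 15 trans-3,5-disubstituted lactone
Product: 16 (3R,5R)-3-{(2R)-2-[(tert-butyldimethylsilyl)oxy]-4-[4-(methoxymethoxy)phenyl]butyl}-5-[4-(methoxymethoxy)phenyl]oxolan-2-ol (mixture of anomers)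
Conditions: i-Bu2AlH (1.2 equiv), CH2Cl2, −78 °C
Reagents that add atoms: none
Why: Partial reduction of the lactone; the tetrahedral aluminium hemiacetal is stable at −78 °C, so the reaction should stop at the lactol.

Step 10
Reactants: 16 lactol
Product: 17 (1R,3R,5R)-5-[(tert-butyldimethylsilyl)oxy]-3-ethynyl-1,7-bis[4-(methoxymethoxy)phenyl]heptan-1-ol
Conditions: dimethyl (1-diazo-2-oxopropyl)phosphonate, K2CO3, MeOH, 0 °C → rt
Reagents that add atoms: dimethyl (1-diazo-2-oxopropyl)phosphonate (one carbon), CC(=O)C(=[N+]=[N-])P(=O)(OC)OC
Why: Ohira–Bestmann (Seyferth–Gilbert) homologation of the masked aldehyde; the open hydroxy aldehyde reacts with the diazophosphonate anion and a 1,2-hydrogen shift gives the terminal alkyne, adding the carbon that becomes C8a while C4 should keep its configuration.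

Step 11
Reactants: 17 alkynol
Product: 18 (1R,3S,5R)-5-[(tert-butyldimethylsilyl)oxy]-3-ethynyl-1,7-bis[4-(methoxymethoxy)phenyl]-1-[(triethylsilyl)oxy]heptane
Conditions: TESCl, imidazole, CH2Cl2, 0 °C
Reagents that add atoms: triethylsilyl chloride (TESCl), CC[Si](CC)(CC)Cl
Why: Silylation of the benzylic alcohol with the more labile triethylsilyl group, chosen so that this oxygen can later be unmasked while the C2' silyl ether stays.

Step 12
Reactants: 18 terminal alkyne
Product: 21 (1R,3S,5R)-5-[(tert-butyldimethylsilyl)oxy]-1,7-bis[4-(methoxymethoxy)phenyl]-1-[(triethylsilyl)oxy]-3-{[(triisopropylsilyl)oxy]ethynyl}heptane, via lithium acetylide 19 (not isolated), via lithium ynolate 20 (not isolated)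
Conditions: n-BuLi, THF, −78 °C; LiOO-t-Bu (from t-BuOOH and LiN(SiMe3)2), −78 → 0 °C; TIPSOTf, −78 → 0 °C
Reagents that add atoms: tert-butyl hydroperoxide (one oxygen), CC(C)(C)OO; triisopropylsilyl trifluoromethanesulfonate (TIPSOTf), CC(C)[Si](C(C)C)(C(C)C)OS(=O)(=O)C(F)(F)F
Why: Oxidation of a lithium acetylide by lithium tert-butyl peroxide gives the lithium ynolate, and the bulky silyl triflate should silylate it on oxygen to the isolable triisopropylsilyl ynol ether; nothing touches the propargylic stereocentre.

Step 13
Reactants: 22 3,3-dimethoxybutan-2-one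
Product: 23 3-methoxybut-3-en-2-one
Conditions: TsOH·H2O (cat.), 140 °C, MeOH distilled off
Reagents that add atoms: none
Why: Acid-catalysed loss of methanol from the α-keto ketal (ketal to enol ether elimination), driven by removing methanol.

Step 14
Reactants: 23 3-methoxybut-3-en-2-one
Product: 25 1-diazo-3-methoxybut-3-en-2-one, via trifluoroacetyl diketone 24 (not isolated)
Conditions: LiN(SiMe3)2, THF, −78 °C; CF3CO2CH2CF3; then MsN3, Et3N, H2O, MeCN, rt
Reagents that add atoms: methanesulfonyl azide (two nitrogens), CS(=O)(=O)N=[N+]=[N-]
Why: Detrifluoroacetylative diazo transfer; the only enolisable position is trifluoroacetylated and the activated diketone takes the diazo group from the sulfonyl azide with loss of the trifluoroacetyl group, which avoids treating an enoyl chloride with a diazoalkane.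

Step 15
Reactants: 21 triisopropylsilyl ynol ether; 25 1-diazo-3-methoxybut-3-en-2-one
Product: 29 2-{(1R,3S,5R)-5-[(tert-butyldimethylsilyl)oxy]-1,7-bis[4-(methoxymethoxy)phenyl]-1-[(triethylsilyl)oxy]heptan-3-yl}-5-methoxy-3-[(triisopropylsilyl)oxy]phenol, via vinylketene 26 (not isolated), via vinylcyclobutenone 27 (not isolated), via dienylketene 28 (not isolated)
Conditions: hν (300 nm), CH2Cl2, rt; then toluene, 80 °C
Reagents that add atoms: none
Why: Light expels N2 from 25 and Wolff rearrangement (migration of the 1-methoxyvinyl group) gives vinylketene 26. Its electrophilic carbonyl carbon bonds to the alkyne carbon of 21 that carries the C4 chain and its α-carbon to the siloxy carbon in a polarised [2+2] addition (C4a–C5 and C8–C8a), giving cyclobutenone 27. Four-electron electrocyclic opening of 27 gives dienylketene 28, whose six-electron electrocyclisation forms C5–C6 and closes ring A; tautomerisation of the cyclohexadienone gives phenol 29. This is the known vinylketene–siloxyalkyne benzannulation (Danheiser benzannulation in its photochemical Wolff variant), applied here to a branched ynol ether. Ring A is closed by the thermal disrotatory 6π electrocyclisation, the only ring closure that persists. No stereocentre is created: the sp3 carbon of 27 is transient and the propargylic centre C4 is a spectator. The one regiochemistry needed is secured by the matched polarity of the ketene (electrophilic at the carbonyl carbon) and the ynol ether (nucleophilic at the carbon β to oxygen), and the ketene meets no O–H bond because 21 is fully protected; brief heating should complete the electrocyclic steps.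

Step 16
Reactants: 29 ring A phenol
Product: 30 methoxymethyl ether of 29 at the C5 oxygen, (1R,3S,5R) chain
Conditions: MOMCl, i-Pr2NEt, CH2Cl2, 0 → 40 °C
Reagents that add atoms: chloromethyl methyl ether (MOMCl), COCCl
Why: The only free hydroxyl (C5) is alkylated so that, after the next step, the C8a oxygen is the single free phenol of ring A; this keeps the two flanking oxygens distinct.

Step 17
Reactants: 30 C5 methoxymethyl ether
Product: 31 2-{(1R,3R,5R)-5-[(tert-butyldimethylsilyl)oxy]-1-hydroxy-1,7-bis[4-(methoxymethoxy)phenyl]heptan-3-yl}-5-methoxy-3-(methoxymethoxy)phenol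
Conditions: Bu4NF (2.2 equiv), THF, 0 °C
Reagents that add atoms: none
Why: Fluoride should cleave the aryl silyl ether (phenoxide leaving group) and the triethylsilyl ether much faster than the hindered secondary tert-butyldimethylsilyl ether at 0 °C, releasing the C8a phenol and the C2 carbinol while C2' stays protected.

Step 18
Reactants: 31 phenol carbinol
Product: 32 tert-butyl({(2R)-1-[(2R,4R)-7-methoxy-5-(methoxymethoxy)-2-[4-(methoxymethoxy)phenyl]chroman-4-yl]-4-[4-(methoxymethoxy)phenyl]butan-2-yl}oxy)dimethylsilane (2,4-trans)
Conditions: CSA (10 mol %), CH2Cl2 (0.01 M), 0 °C → rt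
Reagents that add atoms: none
Why: Acid-catalysed dehydrative etherification through the para-alkoxybenzylic cation at C2 (SN1), the classical flavan ring closure; the C8a phenol should capture the cation in a chair-like transition state with the C4 chain pseudoaxial (away from the C5 oxygen) and the aryl group pseudoequatorial, which is the 2,4-trans chroman. The same isomer is the thermodynamic one, so reversible ionisation can only reinforce it.

Step 19
Reactants: 32 2,4-trans chroman
Product: 33 8-bromo derivative of 32, (2R,4R), side chain (2R)
Conditions: NBS (1.0 equiv), CH2Cl2, −78 → −30 °C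
Reagents that add atoms: N-bromosuccinimide, O=C1CCC(=O)N1Br
Why: Electrophilic aromatic bromination of the phloroglucinol triether; C8 (between the methyl ether and the ring oxygen) should be preferred over C6 (between two free alkoxy groups, the C5 acetal being pushed toward C6 by the C4 chain), as is usual for 5,7-dialkoxy flavan-type chromans, and the anisole-type rings are far less reactive at low temperature.

Step 20
Reactants: 34 (E)-3-(4-hydroxyphenyl)prop-2-enoic acid
Product: 35 methoxymethyl (E)-3-[4-(methoxymethoxy)phenyl]prop-2-enoate
Conditions: MOMCl (2.4 equiv), i-Pr2NEt, CH2Cl2, 0 °C → rt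
Reagents that add atoms: chloromethyl methyl ether (MOMCl), COCCl
Why: Double O-alkylation as in step 1 protects the phenol and gives an activated ester for aminolysis.

Step 21
Reactants: 35 methoxymethyl (E)-3-[4-(methoxymethoxy)phenyl]prop-2-enoate
Product: 36 (E)-N-methoxy-3-[4-(methoxymethoxy)phenyl]-N-methylprop-2-enamide
Conditions: MeNHOMe·HCl, i-PrMgCl, THF, −20 °C
Reagents that add atoms: N,O-dimethylhydroxylamine hydrochloride, CNOC.Cl
Why: Aminolysis of the activated ester by the magnesium amide of N,O-dimethylhydroxylamine (Weinreb amide synthesis from an ester); attack at the acyl carbon should be faster than conjugate addition.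

Step 22
Reactants: 33 8-bromochroman; 36 Weinreb amide
Product: 38 (E)-1-[(2R,4R)-4-{(2R)-2-[(tert-butyldimethylsilyl)oxy]-4-[4-(methoxymethoxy)phenyl]butyl}-7-methoxy-5-(methoxymethoxy)-2-[4-(methoxymethoxy)phenyl]chroman-8-yl]-3-[4-(methoxymethoxy)phenyl]prop-2-en-1-one, via aryllithium 37 (not isolated)
Conditions: t-BuLi (2.1 equiv), THF, −78 °C; then 36, −78 → −20 °C
Reagents that add atoms: none
Why: Bromine–lithium exchange at −78 °C is faster than ortho-metalation, and the 2,6-dialkoxyaryllithium should add 1,2 to the Weinreb amide to give a chelated adduct that releases the enone only on work-up (Weinreb ketone synthesis), so over-addition and conjugate addition should not occur and the (E)-alkene is kept.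

Step 23
Reactants: 38 fully protected chalcone
Product: 39 (E)-1-{(2R,4S)-5-hydroxy-4-[(2R)-2-hydroxy-4-(4-hydroxyphenyl)butyl]-2-(4-hydroxyphenyl)-7-methoxychroman-8-yl}-3-(4-hydroxyphenyl)prop-2-en-1-one
Conditions: HCl (3 M, aq), MeOH/THF, rt → 40 °C
Reagents that add atoms: none
Why: Acid-catalysed cleavage of the four aryl methoxymethyl acetals and the secondary silyl ether in one operation; the ketone has no ortho hydroxyl, so no flavanone can form, and the mild temperature is chosen to keep the C2–O1 bond from ionising.

## Compound list

1 | 4-(4-hydroxyphenyl)-4-oxobutanoic acid | OC(=O)CCC(=O)c1ccc(O)cc1 | starting material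
2 | methoxymethyl 4-[4-(methoxymethoxy)phenyl]-4-oxobutanoate | COCOC(=O)CCC(=O)c1ccc(OCOC)cc1 | intermediate
3 | methoxymethyl (4R)-4-hydroxy-4-[4-(methoxymethoxy)phenyl]butanoate | COCOC(=O)CC[C@@H](O)c1ccc(OCOC)cc1 | intermediate (not isolated)
4 | (5R)-5-[4-(methoxymethoxy)phenyl]oxolan-2-one | O=C1O[C@@H](c2ccc(OCOC)cc2)CC1 | intermediate
5 | 4-(hydroxymethyl)phenol | OCc1ccc(O)cc1 | starting material
6 | [4-(methoxymethoxy)phenyl]methanol | OCc1ccc(OCOC)cc1 | intermediate
7 | 4-(methoxymethoxy)benzyl methanesulfonate | CS(=O)(=O)OCc1ccc(OCOC)cc1 | intermediate (not isolated)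
8 | 1-(chloromethyl)-4-(methoxymethoxy)benzene | ClCc1ccc(OCOC)cc1 | intermediate
9 | (R)-epichlorohydrin, (2R)-2-(chloromethyl)oxirane | ClC[C@H]1CO1 | starting material
10 | [4-(methoxymethoxy)benzyl]magnesium chloride | Cl[Mg]Cc1ccc(OCOC)cc1 | intermediate (not isolated)
11 | (2R)-1-chloro-4-[4-(methoxymethoxy)phenyl]butan-2-ol | ClC[C@H](O)CCc1ccc(OCOC)cc1 | intermediate
12 | tert-butyl{[(2R)-1-chloro-4-[4-(methoxymethoxy)phenyl]butan-2-yl]oxy}dimethylsilane | ClC[C@H](O[Si](C)(C)C(C)(C)C)CCc1ccc(OCOC)cc1 | intermediate
13 | tert-butyl{[(2R)-1-iodo-4-[4-(methoxymethoxy)phenyl]butan-2-yl]oxy}dimethylsilane | IC[C@H](O[Si](C)(C)C(C)(C)C)CCc1ccc(OCOC)cc1 | intermediate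
14 | lithium enolate of 4, lithium (5R)-5-[4-(methoxymethoxy)phenyl]-4,5-dihydrofuran-2-olate | [Li+].[O-]C1=CC[C@H](c2ccc(OCOC)cc2)O1 | intermediate (not isolated)
15 | (3R,5R)-3-{(2R)-2-[(tert-butyldimethylsilyl)oxy]-4-[4-(methoxymethoxy)phenyl]butyl}-5-[4-(methoxymethoxy)phenyl]oxolan-2-one (3,5-trans) | O=C1O[C@@H](c2ccc(OCOC)cc2)C[C@@H]1C[C@H](O[Si](C)(C)C(C)(C)C)CCc1ccc(OCOC)cc1 | intermediate
16 | (3R,5R)-3-{(2R)-2-[(tert-butyldimethylsilyl)oxy]-4-[4-(methoxymethoxy)phenyl]butyl}-5-[4-(methoxymethoxy)phenyl]oxolan-2-ol (anomers) | OC1O[C@@H](c2ccc(OCOC)cc2)C[C@@H]1C[C@H](O[Si](C)(C)C(C)(C)C)CCc1ccc(OCOC)cc1 | intermediate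
17 | (1R,3R,5R)-5-[(tert-butyldimethylsilyl)oxy]-3-ethynyl-1,7-bis[4-(methoxymethoxy)phenyl]heptan-1-ol | C#C[C@H](C[C@@H](O)c1ccc(OCOC)cc1)C[C@H](O[Si](C)(C)C(C)(C)C)CCc1ccc(OCOC)cc1 | intermediate
18 | (1R,3S,5R)-5-[(tert-butyldimethylsilyl)oxy]-3-ethynyl-1,7-bis[4-(methoxymethoxy)phenyl]-1-[(triethylsilyl)oxy]heptane | C#C[C@H](C[C@@H](O[Si](CC)(CC)CC)c1ccc(OCOC)cc1)C[C@H](O[Si](C)(C)C(C)(C)C)CCc1ccc(OCOC)cc1 | intermediate
19 | lithium acetylide of 18 | [Li]C#C[C@H](C[C@@H](O[Si](CC)(CC)CC)c1ccc(OCOC)cc1)C[C@H](O[Si](C)(C)C(C)(C)C)CCc1ccc(OCOC)cc1 | intermediate (not isolated)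
20 | lithium ynolate derived from 19 (oxygen on the former terminal alkyne carbon) | [Li]OC#C[C@H](C[C@@H](O[Si](CC)(CC)CC)c1ccc(OCOC)cc1)C[C@H](O[Si](C)(C)C(C)(C)C)CCc1ccc(OCOC)cc1 | intermediate (not isolated)
21 | (1R,3S,5R)-5-[(tert-butyldimethylsilyl)oxy]-1,7-bis[4-(methoxymethoxy)phenyl]-1-[(triethylsilyl)oxy]-3-{[(triisopropylsilyl)oxy]ethynyl}heptane | CC(C)[Si](C(C)C)(C(C)C)OC#C[C@H](C[C@@H](O[Si](CC)(CC)CC)c1ccc(OCOC)cc1)C[C@H](O[Si](C)(C)C(C)(C)C)CCc1ccc(OCOC)cc1 | intermediate (key-step precursor)
22 | 3,3-dimethoxybutan-2-one | CC(=O)C(C)(OC)OC | starting material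
23 | 3-methoxybut-3-en-2-one | C=C(OC)C(C)=O | intermediate
24 | 1,1,1-trifluoro-5-methoxyhex-5-ene-2,4-dione | C=C(OC)C(=O)CC(=O)C(F)(F)F | intermediate (not isolated)
25 | 1-diazo-3-methoxybut-3-en-2-one | C=C(OC)C(=O)C=[N+]=[N-] | intermediate (key-step precursor)
26 | 3-methoxybuta-1,3-dien-1-one (vinylketene) | C=C(OC)C=C=O | intermediate (not isolated)
27 | 4-(1-methoxyethenyl)-3-[(triisopropylsilyl)oxy]cyclobut-2-en-1-one carrying the C4 chain of 21 on C2 (ring sp3 carbon unassigned) | C=C(OC)C1C(=O)C(=C1O[Si](C(C)C)(C(C)C)C(C)C)[C@H](C[C@@H](O[Si](CC)(CC)CC)c1ccc(OCOC)cc1)C[C@H](O[Si](C)(C)C(C)(C)C)CCc1ccc(OCOC)cc1 | intermediate (not isolated)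
28 | dienylketene from ring opening of 27 | C=C(OC)C=C(O[Si](C(C)C)(C(C)C)C(C)C)C(=C=O)[C@H](C[C@@H](O[Si](CC)(CC)CC)c1ccc(OCOC)cc1)C[C@H](O[Si](C)(C)C(C)(C)C)CCc1ccc(OCOC)cc1 | intermediate (not isolated)
29 | 2-{(1R,3S,5R)-5-[(tert-butyldimethylsilyl)oxy]-1,7-bis[4-(methoxymethoxy)phenyl]-1-[(triethylsilyl)oxy]heptan-3-yl}-5-methoxy-3-[(triisopropylsilyl)oxy]phenol | COc1cc(O)c(c(O[Si](C(C)C)(C(C)C)C(C)C)c1)[C@H](C[C@@H](O[Si](CC)(CC)CC)c1ccc(OCOC)cc1)C[C@H](O[Si](C)(C)C(C)(C)C)CCc1ccc(OCOC)cc1 | intermediate (key-step product)
30 | methoxymethyl ether of 29 at the C5 oxygen, (1R,3S,5R) chain | COCOc1cc(OC)cc(O[Si](C(C)C)(C(C)C)C(C)C)c1[C@H](C[C@@H](O[Si](CC)(CC)CC)c1ccc(OCOC)cc1)C[C@H](O[Si](C)(C)C(C)(C)C)CCc1ccc(OCOC)cc1 | intermediate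
31 | 2-{(1R,3R,5R)-5-[(tert-butyldimethylsilyl)oxy]-1-hydroxy-1,7-bis[4-(methoxymethoxy)phenyl]heptan-3-yl}-5-methoxy-3-(methoxymethoxy)phenol | COCOc1cc(OC)cc(O)c1[C@H](C[C@@H](O)c1ccc(OCOC)cc1)C[C@H](O[Si](C)(C)C(C)(C)C)CCc1ccc(OCOC)cc1 | intermediate
32 | tert-butyl({(2R)-1-[(2R,4R)-7-methoxy-5-(methoxymethoxy)-2-[4-(methoxymethoxy)phenyl]chroman-4-yl]-4-[4-(methoxymethoxy)phenyl]butan-2-yl}oxy)dimethylsilane (2,4-trans) | COc1cc(OCOC)c2c(c1)O[C@@H](c1ccc(OCOC)cc1)C[C@@H]2C[C@H](O[Si](C)(C)C(C)(C)C)CCc1ccc(OCOC)cc1 | intermediate
33 | 8-bromo derivative of 32, (2R,4R), side chain (2R) | COc1cc(OCOC)c2c(c1Br)O[C@@H](c1ccc(OCOC)cc1)C[C@@H]2C[C@H](O[Si](C)(C)C(C)(C)C)CCc1ccc(OCOC)cc1 | intermediate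
34 | (E)-3-(4-hydroxyphenyl)prop-2-enoic acid | OC(=O)/C=C/c1ccc(O)cc1 | starting material
35 | methoxymethyl (E)-3-[4-(methoxymethoxy)phenyl]prop-2-enoate | COCOC(=O)/C=C/c1ccc(OCOC)cc1 | intermediate
36 | (E)-N-methoxy-3-[4-(methoxymethoxy)phenyl]-N-methylprop-2-enamide | CON(C)C(=O)/C=C/c1ccc(OCOC)cc1 | intermediate
37 | C8 aryllithium derived from 33 | COc1cc(OCOC)c2c(c1[Li])O[C@@H](c1ccc(OCOC)cc1)C[C@@H]2C[C@H](O[Si](C)(C)C(C)(C)C)CCc1ccc(OCOC)cc1 | intermediate (not isolated)
38 | (E)-1-[(2R,4R)-4-{(2R)-2-[(tert-butyldimethylsilyl)oxy]-4-[4-(methoxymethoxy)phenyl]butyl}-7-methoxy-5-(methoxymethoxy)-2-[4-(methoxymethoxy)phenyl]chroman-8-yl]-3-[4-(methoxymethoxy)phenyl]prop-2-en-1-one | COc1cc(OCOC)c2c(c1C(=O)/C=C/c1ccc(OCOC)cc1)O[C@@H](c1ccc(OCOC)cc1)C[C@@H]2C[C@H](O[Si](C)(C)C(C)(C)C)CCc1ccc(OCOC)cc1 | intermediate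
39 | (E)-1-{(2R,4S)-5-hydroxy-4-[(2R)-2-hydroxy-4-(4-hydroxyphenyl)butyl]-2-(4-hydroxyphenyl)-7-methoxychroman-8-yl}-3-(4-hydroxyphenyl)prop-2-en-1-one | COc1cc(O)c2c(c1C(=O)/C=C/c1ccc(O)cc1)O[C@@H](c1ccc(O)cc1)C[C@@H]2C[C@H](O)CCc1ccc(O)cc1 | target

## Step count and least certain steps

Total step count: 23. Longest linear sequence: 17 steps (steps 3–12, 15–19, 22 and 23, from 5 to 39). The branches from 1, 22 and 34 have two steps each.

**Step 15 (key step).** The most likely failure is a slow [2+2] addition of the ketene to the α-branched ynol ether. Ketene dimerisation, acylation of the product phenol by further ketene, or stalling at the cyclobutenone stage could then take over, and light absorption by the aryl ethers may add to this. Fallback: setting out from 21, the same vinylketene 26 is generated without light by 1,4-dehydrochlorination of (E)-3-methoxybut-2-enoyl chloride F1 with Et3N in toluene at 80–110 °C in the presence of 21, followed by the thermal benzannulation cascade. The route is rejoined at 29.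

**Step 8.** SN2 displacement at the β-silyloxy, β-branched iodide may be slow, so that on warming the enolate is consumed by proton transfer or the trans selectivity erodes. Fallback: the electrophile is changed to an epoxide opened by an aluminium enolate. Chlorohydrin 11 is closed with aqueous NaOH to (2R)-2-{2-[4-(methoxymethoxy)phenyl]ethyl}oxirane F2. Lithium enolate 14 (from 4) is transmetallated with Et2AlCl to the diethylaluminium enolate F3, which opens F2 at its terminal carbon to the hydroxy lactone F4. Silylation of F4 (TBSCl, imidazole) rejoins the route at 15.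

**Step 18.** The C2 cation may be captured by the side-chain silyl ether oxygen (closing an oxane with loss of the silyl group), the trans preference may be incomplete, or an aryl acetal may be lost under the acid. Fallback: from 31, the benzylic hydroxyl is exchanged for chloride under neutral conditions (PPh3, CCl4) to give the benzylic chloride F5 (C2 epimers). The ring is then closed with K2CO3 in acetone by the C8a phenoxide, a far better nucleophile than the silyl ether oxygen, with no acid present. The route is rejoined at 32.

**Step 19.** Bromination may occur at C6 instead of C8, because both positions are activated by three oxygens and only steric and conformational bias tells them apart. Fallback: bromine is introduced before ring closure, where the free C8a phenol directs it. From 31, amine-mediated ortho-bromination (NBS, catalytic i-Pr2NH, CH2Cl2, −78 °C) should give the C8 bromophenol F6, since C8 is the only free ortho position. Acid-catalysed closure as in step 18 then rejoins the route at 33.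

**Step 23.** Acid may ionise the C2–O1 bond of the deprotected product, leading to epimerisation at C2 or capture by the freed C2' hydroxyl (ring transposition); the C5 acetal para to the acyl group may also cleave slowly. Fallback: from 38, the acetals are exchanged for silyl ethers without protic acid (TMSOTf, 2,2'-bipyridyl, CH2Cl2, 0 °C), which should give the tetrakis(trimethylsilyl) ether F7. Buffered fluoride (HF·pyridine, THF/pyridine) then removes all five silyl groups and rejoins the route at 39.

## Further compounds

F1 | step 15 | (E)-3-methoxybut-2-enoyl chloride | CO/C(C)=C/C(Cl)=O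
F2 | step 8 | (2R)-2-{2-[4-(methoxymethoxy)phenyl]ethyl}oxirane | C1O[C@@H]1CCc1ccc(OCOC)cc1
F3 | step 8 | diethylaluminium enolate of 4 | CC[Al](CC)OC1=CC[C@H](c2ccc(OCOC)cc2)O1
F4 | step 8 | (3S,5R)-3-{(2R)-2-hydroxy-4-[4-(methoxymethoxy)phenyl]butyl}-5-[4-(methoxymethoxy)phenyl]oxolan-2-one | O=C1O[C@@H](c2ccc(OCOC)cc2)C[C@@H]1C[C@H](O)CCc1ccc(OCOC)cc1
F5 | step 18 | benzylic chloride from 31 (chlorine in place of the C2 hydroxyl, C2 epimers) | COCOc1cc(OC)cc(O)c1[C@H](CC(Cl)c1ccc(OCOC)cc1)C[C@H](O[Si](C)(C)C(C)(C)C)CCc1ccc(OCOC)cc1
F6 | step 19 | C8 bromophenol from 31, (1R,3R,5R) chain | COCOc1cc(OC)c(Br)c(O)c1[C@H](C[C@@H](O)c1ccc(OCOC)cc1)C[C@H](O[Si](C)(C)C(C)(C)C)CCc1ccc(OCOC)cc1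
F7 | step 23 | tetrakis(trimethylsilyl) ether of the target phenols with the C2' tert-butyldimethylsilyl ether, (2R,4R) | COc1cc(O[Si](C)(C)C)c2c(c1C(=O)/C=C/c1ccc(O[Si](C)(C)C)cc1)O[C@@H](c1ccc(O[Si](C)(C)C)cc1)C[C@@H]2C[C@H](O[Si](C)(C)C(C)(C)C)CCc1ccc(O[Si](C)(C)C)cc1
A1 | alternative 1 | protected 8-acetyl-2,4-trans-chroman, product of the cycloaddition | COc1cc(OCc3ccccc3)c2c(c1C(C)=O)O[C@@H](c1ccc(OC(C)=O)cc1)C[C@@H]2C[C@H](O[Si](C)(C)C(C)(C)C)CCc1ccc(OCc3ccccc3)cc1
A2 | alternative 1 | ortho-hydroxystyrene with the (E)-C4=C1' alkene on C4a and the acetyl group on C8 | CC(=O)c1c(OC)cc(OCc2ccccc2)c(/C=C/[C@H](O[Si](C)(C)C(C)(C)C)CCc2ccc(OCc3ccccc3)cc2)c1O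
A3 | alternative 1 | 4-acetoxystyrene | CC(=O)Oc1ccc(C=C)cc1
A4 | alternative 2 | fully silylated target, product of the aryne cascade | COc1cc(O[Si](C)(C)C(C)(C)C)c2c(c1C(=O)/C=C/c1ccc(O[Si](C)(C)C(C)(C)C)cc1)O[C@@H](c1ccc(O[Si](C)(C)C(C)(C)C)cc1)C[C@@H]2C[C@H](O[Si](C)(C)C(C)(C)C)CCc1ccc(O[Si](C)(C)C(C)(C)C)cc1
A5 | alternative 2 | bromoarene carbinol with bromine on C8a and a free (2R) hydroxyl on C2 | COc1cc(O[Si](C)(C)C(C)(C)C)c(c(Br)c1)[C@H](C[C@@H](O)c1ccc(O[Si](C)(C)C(C)(C)C)cc1)C[C@H](O[Si](C)(C)C(C)(C)C)CCc1ccc(O[Si](C)(C)C(C)(C)C)cc1
A6 | alternative 2 | (E)-3-{4-[(tert-butyldimethylsilyl)oxy]phenyl}-N-methoxy-N-methylprop-2-enamide | CON(C)C(=O)/C=C/c1ccc(O[Si](C)(C)C(C)(C)C)cc1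
A7 | alternative 3 | 8-acetyl-2,4-trans-chroman with a free phenol on the C2 aryl ring, product of the oxidative closure | CC(=O)c1c(OC)cc(OC(=O)C(C)(C)C)c2c1O[C@@H](c1ccc(O)cc1)C[C@@H]2C[C@H](O[Si](C)(C)C(C)(C)C)CCc1ccc(OC(=O)C(C)(C)C)cc1
A8 | alternative 3 | open-chain phenol with a 2-(4-hydroxyphenyl)ethyl arm on C4 and free C8a hydroxyl | CC(=O)c1c(OC)cc(OC(=O)C(C)(C)C)c(c1O)[C@H](CCc1ccc(O)cc1)C[C@H](O[Si](C)(C)C(C)(C)C)CCc1ccc(OC(=O)C(C)(C)C)cc1
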